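Its constants were drawn at random within sensible limits, and the outcome is calculated.

The charge held 0.20 mM of first end groups against 0.210 mM of second end groups, so first end groups were the limiting reagent, with 0.0100 mM of second end groups spare.

| flask | first end groups | second end groups | time | remark |
|---|---|---|---|---|
| elm | 0.20 mM | 0.210 mM (fed, over 7.50 s) | 15 s | all but second end groups at the start; second end groups goes in evenly over 7.50 s, the run ends at 15 s |
| larch | 0.20 mM | 0.210 mM | 15 s | everything together in a closed stirred flask, run for 15 s |
| ash | 0.20 mM | 0.210 mM |  | a single well-mixed tank run continuously and read at steady state, 15 s in it on average |
| cedar | 0.20 mM | 0.210 mM |  | one stirred flow tank at steady state, fed with the mixture as stated, mean residence time 150 s |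

    first end groups + second end groups ⇌ links (K1 = 31000 /M, k1 = 850 /M/s)
    first end groups + second end groups → rings, rate k2*[first end groups] as long as [second end groups] is above zero (k2 = 0.061 /s)

- the set-up with the highest share of links in all that became links or rings, at the outlet or at the end ("none" if the first two lie within 2 percentage points) (elm / larch / ash / cedar / none)
- share of links in all that became links or rings, at the outlet or at the end, elm
- share of links in all that became links or rings, at the outlet or at the end, larch
- share of links in all that became links or rings, at the outlet or at the end, ash
- share of links in all that became links or rings, at the outlet or at the end, cedar

- the stated concentrations are those of everything mixed, before any reaction; amounts are the same in each set-up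
- the feed brings no volume worth counting
- run time (elm): 15 s

**Step one, the end state.** Rings have no back step, so I took rings as the end state of a long stay and links as a stock on the way. Links break apart with k_d, the forward constant over the equilibrium constant, 0.0274 /s. That is a lifetime of 36.5 s, longer than 15 s but shorter than 150 s.

**Step two, the rate ratio.** With [A] and [B] the concentrations of first and second end groups, [A] cancels from link rate over ring rate, which leaves [B]/B*. Here B* = 0.0718 mM is the crossing concentration, the concentration of second end groups at which links and rings form equally fast. This ratio is a selectivity factor, and at the charge it is 2.93.

**Step three, the tank rule.** In a steady stirred tank with mean residence time τ, links are also lost by breaking apart, so links over rings is R = ([B]/B*)/(1 + k_d τ). For ash the divisor is 1.41.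

**Step four, a first number.** With [B] held at the charge, ash gives R = 2.07, a links share of 67.4%.

**Step five, the weak link reforged.** The ash tank does not hold the charge, because [B] = [A] + 0.0100 mM. The balance of first end groups then gives a quadratic, with [A] = 0.0746 mM and [B] = 0.0846 mM. So R = 0.836, and I committed to 45.5% for ash. My own reckoning stopped at ash, and I did not rank the flasks.

The forecast named larch as best, with 38% for elm, 53% for larch, 45.5% for ash and 7.2% for cedar, holding that “the all-at-once flask favours links most”.

The simulation gave larch as best, with 38.2% for elm, 53.4% for larch, 45.5% for ash and 7.20% for cedar. The cedar tank stood at 0.0284 mM of second end groups, below the crossing concentration of 0.0718 mM, while the ash tank stood at 0.0846 mM, above it. Put into the tank rule for cedar, [B]/B* is 0.396 and the divisor is 5.11, so R = 0.0775, a links share of about 7.19% in cedar.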